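The flasks asked about cannot be read off an earlier run: gamma has blue's temperature at another charge, and delta, eta and beta go in by paths that ochre, blue and grey did not take.

| flask | first end groups | second end groups | temperature | remark | time |
|---|---|---|---|---|---|
| ochre | 0.40 M | 0.98 equiv | 10 °C | run made earlier |  |
| blue | 0.27 M | 0.98 equiv | 25 °C | run made earlier |  |
| grey | 0.60 M | 0.98 equiv | 10 °C | run made earlier |  |
| gamma | 0.40 M | 0.980 equiv | 25 °C | everything together at the start | 20 min |
| delta | 0.40 M (fed, over 8.0 min) | 0.980 equiv |  | the addition at 5 °C, then warmed to 25 °C; the feed brings no volume worth counting | 20 min |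
| eta | 0.40 M | 0.980 equiv (in portions, 4, over 8.0 min) | 25 °C | first portion at the start, last at 8.0 min | 20 min |
| beta | 0.40 M | 0.980 equiv (fed, over 8.0 min) | 25 °C | all else is in the flask from the start; the feed brings no volume worth counting | 20 min |

- ochre (time / min: links / %): 4.00: 86.1; 8.00: 85.7; 12.0: 87.0; 15.0: 83.5; 20.0: 78.2; 25.0: 76.6
- blue (time / min: links / %): 1.33: 79.5; 4.00: 73.6; 8.00: 58.3; 10.0: 49.8; 15.0: 37.4; 20.0: 30.7
- grey (time / min: links / %): 6.00: 89.5; 12.0: 83.2; 20.0: 78.7; 25.0: 74.4; 30.0: 71.7; 40.0: 64.3

(scatter of a reading: 1 percentage point)



1. the flask with the highest amount of links, in percent of the first end groups charged ("all alike" if they lie within 1.5 percentage points) (gamma / delta / eta / beta / all alike)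
2. final links, as a percentage of the first end groups charged, in gamma
3. final links, as a percentage of the first end groups charged, in delta
4. final links, as a percentage of the first end groups charged, in eta
5. final links, as a percentage of the first end groups charged, in beta

A bench rule can bridge the gap: treat the loss as first-order, so that links halve in a fixed time, and count each link's age from its mean moment of birth. Blue falls from 73.6% at 4.00 min to 37.4% at 15.0 min, and these two readings, with their scatter, give as a reading the link half-life, the time in which links at 25 °C halve, 11.3 min. Run back to zero age, those readings give a start of 94.1% of the charge.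

Ochre at 10 °C reads a half-life of 125 min, longer than 20 min, and delta's feed runs at 5 °C, so delta's links are reckoned newborn at 8.0 min. Steady feeding and equal portions both place the mean birth at 4.00 min. The reckoning therefore gives 27.6% in gamma, 45.1% in delta, and 35.3% in eta and beta.

The doubt about the rule lies in the charge. Grey, at 1.50 times ochre's charge, reads a half-life of 71.3 min, shorter by a factor of 1.75. Ochre's fall is just 9.5 percentage points against a scatter of 1 point, however, so that factor is a loose reading. If it is real, blue's half-life does not carry over unscaled to gamma, which holds 1.48 times blue's charge; this reckoning keeps the half-life unscaled and accepts that risk.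

The forecast differs, in its words “I scale time by concentration”, and gives 22% for gamma, 33% for delta, 23% for eta, 24% for beta, with delta highest.

The simulation gives 29.7% in gamma, 44.2% in delta, 32.6% in eta and 33.3% in beta, with delta highest.

    first end groups + links → side product (k = 0.00240 L mol⁻¹ s⁻¹, Ea = 68.0 kJ mol⁻¹)
    links ⇌ isomer of the product (K = 1.90, k = 6.40 × 10⁻⁴ s⁻¹, Ea = 84.0 kJ mol⁻¹, ΔH = 2.00 kJ mol⁻¹)
    links → over-reaction product (k = 5.20 × 10⁻⁴ s⁻¹, Ea = 99.0 kJ mol⁻¹)
    first end groups + second end groups → links + by-product (k = 0.370 L mol⁻¹ s⁻¹, Ea = 61.0 kJ mol⁻¹)
    (constants at 25 °C)

In delta the forward half-life of links going to isomer of the product is 3.4 h at 5.00 min, longer than 20 min, but 18 min at 20.0 min. Delta holds 74.3% links and 23.4% first end groups at 8.00 min, and their sum, counted as links from that moment and aged 12.0 min by the link half-life, gives 46.8% against the 44.2% found. Gamma holds 50.7% links at 10.0 min, which the same half-life takes to 27.5% at 20 min, against the 29.7% found.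

The numbers in the tables stem from a simulated flask for substances that don't exist; the scatter is artificial.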